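**Plan**

- Labels: ring B is C5(O, isopropenyl)–C6–C7–C8(Me)–C9(quaternary)–C10(H); C20 is the lactone carbonyl on C9; C1–C3 is the ester chain on C10; C11–C12 link C9 to the butenolide carbon C13.
- Enabling feature: the γ-lactone ring (O, C20, C9, C10, C5) shares C9, C10 and C5 with ring B, and its O-bearing carbon C5 carries an isopropenyl group. This is the pattern left when a malonyl radical adds to a 1,3-diene and an ester traps the resulting allyl cation.
- Retrosynthetic cuts, in order: C12–C13 (sp3–sp2 coupling), C11 (one-carbon insertion next to C9), C9–C10 together with C5–O (key step), C5–isopropenyl and C5–C6 (two couplings on a 1,1-dichloroalkene), C8–C9 (allylic alkylation).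
- Forward: an open chain is assembled from di-tert-butyl malonate, a crotyl carbonate, a dichloroalkene ester and isopropenylzinc bromide. Ring B and the lactone ring then close together in one anodic Mn(OAc)2/Cu(OAc)2 operation, and the remaining ester is grown into the butenolide arm, whose ring is brought in intact.
- Stereochemistry: C8 comes from the [Ir(cod)Cl]2/phosphoramidite catalyst; the Z diene comes from trans-selective monocoupling of the dichloroalkene; C10, C9 and C5 come from the chair transition state of the key step, relayed from C8 and the Z alkene.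

Key step: step 5

Assumption: the (Sa,Sc,Sc) antipode of the phosphoramidite is taken to give the R centre at C8 by the usual facial model of these iridium catalysts; if the sense proves opposite, the mirror-image ligand is used.

**Route**

Step 1
Reactants: 1 di-tert-butyl malonate; 2 (E)-but-2-en-1-yl methyl carbonate
Product: 3 di-tert-butyl (R)-2-(but-3-en-2-yl)malonate
Conditions: [Ir(cod)Cl]2 (2 mol%), BINOL-derived phosphoramidite with N,N-bis[1-(2-methoxyphenyl)ethyl] groups (4 mol%), 1,5,7-triazabicyclo[4.4.0]dec-5-ene (8 mol%), THF, rt to 40 °C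
Reagents that add atoms: none
Why: Iridium-catalysed branched-selective asymmetric allylic alkylation under salt-free conditions, in which the methoxide released from the carbonate deprotonates the malonate and the cyclometalated allyliridium complex is attacked at the methyl-bearing terminus, so C8 is set R under catalyst control.

Step 2
Reactants: 4 methyl 4-oxobutanoate
Product: 5 methyl 5,5-dichloropent-4-enoate
Conditions: PPh3, CCl4, MeCN, 0 °C to rt
Reagents that add atoms: carbon tetrachloride, ClC(Cl)(Cl)Cl
Why: Appel–Ramirez-type dichloromethylenation, in which PPh3 and CCl4 form Ph3P=CCl2 and this ylide olefinates the aldehyde in a Wittig reaction while the methyl ester stays inert.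

Step 3
Reactants: 3 di-tert-butyl (R)-2-(but-3-en-2-yl)malonate; 5 methyl 5,5-dichloropent-4-enoate
Product: 7 di-tert-butyl 2-[(2R,5Z)-5-chloro-9-methoxy-9-oxonon-5-en-2-yl]malonate, via B-alkyl-9-BBN adduct 6 (not isolated)
Conditions: 9-BBN, THF, 0 °C to rt; then 5, Pd2(dba)3 (2.5 mol%), Xantphos (5 mol%), aq. K3PO4, THF, 65 °C
Reagents that add atoms: none
Why: Anti-Markovnikov hydroboration followed by B-alkyl Suzuki–Miyaura monocoupling of a 1,1-dichloroalkene, where oxidative addition takes the C–Cl bond trans to the ester chain and the wide-bite-angle ligand should stop the reaction at the Z chloroalkene, so the C6 chain ends up trans to C1 and C8 is not touched.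

Step 4
Reactants: 7 di-tert-butyl 2-[(2R,5Z)-5-chloro-9-methoxy-9-oxonon-5-en-2-yl]malonate
Product: 8 di-tert-butyl 2-[(2R,5Z)-9-methoxy-9-oxo-5-(prop-1-en-2-yl)non-5-en-2-yl]malonate
Conditions: isopropenylmagnesium bromide, ZnBr2, THF, 0 °C; then 7, Pd(P(t-Bu)3)2 (5 mol%), THF, 50 °C
Reagents that add atoms: isopropenylmagnesium bromide, C=C(C)[Mg]Br (used as isopropenylzinc bromide, C=C(C)[Zn]Br)
Why: Negishi coupling with retention of alkene geometry, in which the bulky electron-rich palladium catalyst inserts into the hindered alkenyl C–Cl bond and the neutral alkenylzinc reagent tolerates the esters and the malonate C–H, placing isopropenyl cis to the C1 chain.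

Step 5
Reactants: 8 di-tert-butyl 2-[(2R,5Z)-9-methoxy-9-oxo-5-(prop-1-en-2-yl)non-5-en-2-yl]malonate
Product: 9 tert-butyl (1R,2R,5S,8R)-8-(3-methoxy-3-oxopropyl)-2-methyl-7-oxo-5-(prop-1-en-2-yl)-6-oxabicyclo[3.2.1]octane-1-carboxylate
Conditions: Mn(OAc)2·4H2O (20 mol%), Cu(OAc)2·H2O (20 mol%), NaOAc, AcOH, 60 °C, divided cell, graphite-felt anode, Pt cathode, constant current (about 2.2 F/mol)
Reagents that add atoms: none
Why: Mn(OAc)3 formed at the anode oxidises the malonate enol to the electrophilic C9 radical, which adds to C10 of the diene; divalent copper then oxidises the allyl radical to an allyl cation, and the axial tert-butyl ester traps it at C5 with loss of isobutene, the closest known reaction type being the Mn(OAc)3/Cu(OAc)2 oxidative malonate cyclisation–lactonisation run with electrochemical turnover of the manganese. Ring B closes 6-endo-trig (C9–C10) and the lactone ring closes by 5-exo attack of the ester carbonyl oxygen on the C5 end of the allyl cation (C5–O), giving the 6-oxabicyclo[3.2.1]octan-7-one. C10 is set in a chair transition state with the C8 methyl equatorial, in which the Z geometry places the C1 chain equatorial and therefore cis to that methyl. C9 and C5 are set together, because only the ester that is axial, and thus cis to both equatorial groups, can reach C5, and the one-atom bridge allows only the cis 1,3-diaxial junction. The step needs attack at C10 in preference to C5 or the diene terminus and needs the mediator to be oxidised before the diene; the first should follow from the fully substituted C5, the tertiary allyl radical that only C10 attack produces and the preference for a six- over a seven-membered ring, the second from the lower oxidation potential of Mn(OAc)2 in buffered AcOH.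

Step 6
Reactants: 9 tert-butyl (1R,2R,5S,8R)-8-(3-methoxy-3-oxopropyl)-2-methyl-7-oxo-5-(prop-1-en-2-yl)-6-oxabicyclo[3.2.1]octane-1-carboxylate
Product: 10 (1R,2R,5S,8R)-8-(3-methoxy-3-oxopropyl)-2-methyl-7-oxo-5-(prop-1-en-2-yl)-6-oxabicyclo[3.2.1]octane-1-carboxylic acid
Conditions: TFA/CH2Cl2 (1:4), 0 °C
Reagents that add atoms: none
Why: Acidolysis of a tert-butyl ester by alkyl–oxygen cleavage leaves the methyl ester untouched; any ionisation of the bridged tertiary allylic lactone should be reversed by the carboxyl group held axially over C5, and the isopropenyl group is deactivated towards protonation by the adjacent C5–O bond.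

Step 7
Reactants: 10 (1R,2R,5S,8R)-8-(3-methoxy-3-oxopropyl)-2-methyl-7-oxo-5-(prop-1-en-2-yl)-6-oxabicyclo[3.2.1]octane-1-carboxylic acid
Product: 12 methyl 3-[(1R,2R,5S,8R)-1-(2-diazoacetyl)-2-methyl-7-oxo-5-(prop-1-en-2-yl)-6-oxabicyclo[3.2.1]octan-8-yl]propanoate, via acid chloride 11 (not isolated)
Conditions: (COCl)2, cat. DMF, CH2Cl2, 0 °C to rt; concentrate; CH2N2 (excess), Et2O, 0 °C
Reagents that add atoms: diazomethane, C=[N+]=[N-]
Why: First half of the Arndt–Eistert homologation, in which the acid chloride acylates diazomethane and a second equivalent takes up the HCl; C9 is quaternary, so nothing can epimerise.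

Step 8
Reactants: 12 methyl 3-[(1R,2R,5S,8R)-1-(2-diazoacetyl)-2-methyl-7-oxo-5-(prop-1-en-2-yl)-6-oxabicyclo[3.2.1]octan-8-yl]propanoate
Product: 14 2-[(1R,2R,5S,8R)-8-(3-methoxy-3-oxopropyl)-2-methyl-7-oxo-5-(prop-1-en-2-yl)-6-oxabicyclo[3.2.1]octan-1-yl]acetic acid, via ketene 13 (not isolated)
Conditions: AgO2CPh (10 mol%), Et3N, THF/H2O (9:1), rt, dark
Reagents that add atoms: water, O
Why: Silver-catalysed Wolff rearrangement, in which loss of N2 and 1,2-shift of C9 with retention give the ketene and water converts it into the homologous acid, so that C11 is now in place.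

Step 9
Reactants: 14 2-[(1R,2R,5S,8R)-8-(3-methoxy-3-oxopropyl)-2-methyl-7-oxo-5-(prop-1-en-2-yl)-6-oxabicyclo[3.2.1]octan-1-yl]acetic acid
Product: 16 methyl 3-[(1R,2R,5S,8R)-1-(2-hydroxyethyl)-2-methyl-7-oxo-5-(prop-1-en-2-yl)-6-oxabicyclo[3.2.1]octan-8-yl]propanoate, via isobutyl carbonic anhydride 15 (not isolated)
Conditions: i-BuOCOCl, N-methylmorpholine, THF, −15 °C; filter; NaBH4, THF/H2O, 0 °C; aq. NH4Cl quench
Reagents that add atoms: none
Why: Reduction of a carboxylic acid through its mixed carbonic anhydride with NaBH4 is selective over the methyl ester, the hindered tertiary lactone and both alkenes (no borane, hence no hydroboration), and the cold buffered quench is meant to keep the new γ-hydroxyl from attacking the doubly neopentyl lactone carbonyl C20.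

Step 10
Reactants: 16 methyl 3-[(1R,2R,5S,8R)-1-(2-hydroxyethyl)-2-methyl-7-oxo-5-(prop-1-en-2-yl)-6-oxabicyclo[3.2.1]octan-8-yl]propanoate
Product: 17 methyl 3-[(1R,2R,5S,8R)-1-(2-iodoethyl)-2-methyl-7-oxo-5-(prop-1-en-2-yl)-6-oxabicyclo[3.2.1]octan-8-yl]propanoate
Conditions: PPh3, I2, imidazole, CH2Cl2, 0 °C
Reagents that add atoms: iodine, II
Why: Appel-type iodination (Garegg–Samuelsson conditions), in which iodide displaces the alkoxyphosphonium salt of the primary alcohol under nearly neutral conditions, removing the hydroxyl that could translactonise.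

Step 11
Reactants: 17 methyl 3-[(1R,2R,5S,8R)-1-(2-iodoethyl)-2-methyl-7-oxo-5-(prop-1-en-2-yl)-6-oxabicyclo[3.2.1]octan-8-yl]propanoate; 18 3-bromofuran-2(5H)-one
Product: 20 methyl 3-[(1R,2R,5S,8R)-2-methyl-7-oxo-1-[2-(2-oxo-2,5-dihydrofuran-3-yl)ethyl]-5-(prop-1-en-2-yl)-6-oxabicyclo[3.2.1]octan-8-yl]propanoate, via alkylzinc iodide 19 (not isolated)
Conditions: Zn dust (activated with TMSCl and 1,2-dibromoethane), LiCl, THF, 40 °C; then 18, Pd(OAc)2 (3 mol%), SPhos (6 mol%), THF, rt
Reagents that add atoms: none
Why: Negishi sp3–sp2 coupling, in which direct zinc insertion into the primary iodide gives an alkylzinc reagent compatible with ester, lactone and alkene, and the palladium catalyst joins it to the activated α-bromobutenolide under neutral conditions without touching any of the four stereocentres.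

**Compound list**

1 | di-tert-butyl malonate | CC(C)(C)OC(=O)CC(=O)OC(C)(C)C | starting material
2 | (E)-but-2-en-1-yl methyl carbonate | C/C=C/COC(=O)OC | starting material
3 | di-tert-butyl (R)-2-(but-3-en-2-yl)malonate | C=C[C@@H](C)C(C(=O)OC(C)(C)C)C(=O)OC(C)(C)C | intermediate
4 | methyl 4-oxobutanoate | COC(=O)CCC=O | starting material
5 | methyl 5,5-dichloropent-4-enoate | COC(=O)CCC=C(Cl)Cl | intermediate
6 | di-tert-butyl (R)-2-[4-(9-borabicyclo[3.3.1]nonan-9-yl)butan-2-yl]malonate | B1(CC[C@@H](C)C(C(=O)OC(C)(C)C)C(=O)OC(C)(C)C)C2CCCC1CCC2 | intermediate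
7 | di-tert-butyl 2-[(2R,5Z)-5-chloro-9-methoxy-9-oxonon-5-en-2-yl]malonate | COC(=O)CC/C=C(\Cl)CC[C@@H](C)C(C(=O)OC(C)(C)C)C(=O)OC(C)(C)C | intermediate
8 | di-tert-butyl 2-[(2R,5Z)-9-methoxy-9-oxo-5-(prop-1-en-2-yl)non-5-en-2-yl]malonate | C=C(C)/C(CC[C@@H](C)C(C(=O)OC(C)(C)C)C(=O)OC(C)(C)C)=C\CCC(=O)OC | intermediate
9 | tert-butyl (1R,2R,5S,8R)-8-(3-methoxy-3-oxopropyl)-2-methyl-7-oxo-5-(prop-1-en-2-yl)-6-oxabicyclo[3.2.1]octane-1-carboxylate | C=C(C)[C@@]12CC[C@@H](C)[C@@](C(=O)OC(C)(C)C)(C(=O)O1)[C@H]2CCC(=O)OC | intermediate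
10 | (1R,2R,5S,8R)-8-(3-methoxy-3-oxopropyl)-2-methyl-7-oxo-5-(prop-1-en-2-yl)-6-oxabicyclo[3.2.1]octane-1-carboxylic acid | C=C(C)[C@@]12CC[C@@H](C)[C@@](C(=O)O)(C(=O)O1)[C@H]2CCC(=O)OC | intermediate
11 | acid chloride of 10 (COCl on the quaternary carbon, all centres as in 10) | C=C(C)[C@@]12CC[C@@H](C)[C@@](C(=O)Cl)(C(=O)O1)[C@H]2CCC(=O)OC | intermediate
12 | methyl 3-[(1R,2R,5S,8R)-1-(2-diazoacetyl)-2-methyl-7-oxo-5-(prop-1-en-2-yl)-6-oxabicyclo[3.2.1]octan-8-yl]propanoate | C=C(C)[C@@]12CC[C@@H](C)[C@@](C(=O)C=[N+]=[N-])(C(=O)O1)[C@H]2CCC(=O)OC | intermediate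
13 | ketene from 12 (CH=C=O on the quaternary carbon, all centres as in 12) | C=C(C)[C@@]12CC[C@@H](C)[C@@](C=C=O)(C(=O)O1)[C@H]2CCC(=O)OC | intermediate
14 | 2-[(1R,2R,5S,8R)-8-(3-methoxy-3-oxopropyl)-2-methyl-7-oxo-5-(prop-1-en-2-yl)-6-oxabicyclo[3.2.1]octan-1-yl]acetic acid | C=C(C)[C@@]12CC[C@@H](C)[C@@](CC(=O)O)(C(=O)O1)[C@H]2CCC(=O)OC | intermediate
15 | mixed isobutyl carbonic anhydride of 14 (all centres as in 14) | C=C(C)[C@@]12CC[C@@H](C)[C@@](CC(=O)OC(=O)OCC(C)C)(C(=O)O1)[C@H]2CCC(=O)OC | intermediate
16 | methyl 3-[(1R,2R,5S,8R)-1-(2-hydroxyethyl)-2-methyl-7-oxo-5-(prop-1-en-2-yl)-6-oxabicyclo[3.2.1]octan-8-yl]propanoate | C=C(C)[C@@]12CC[C@@H](C)[C@@](CCO)(C(=O)O1)[C@H]2CCC(=O)OC | intermediate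
17 | methyl 3-[(1R,2R,5S,8R)-1-(2-iodoethyl)-2-methyl-7-oxo-5-(prop-1-en-2-yl)-6-oxabicyclo[3.2.1]octan-8-yl]propanoate | C=C(C)[C@@]12CC[C@@H](C)[C@@](CCI)(C(=O)O1)[C@H]2CCC(=O)OC | intermediate
18 | 3-bromofuran-2(5H)-one | O=C1OCC=C1Br | starting material
19 | alkylzinc iodide from 17 (CH2CH2ZnI on the quaternary carbon, all centres as in 17) | C=C(C)[C@@]12CC[C@@H](C)[C@@](CC[Zn]I)(C(=O)O1)[C@H]2CCC(=O)OC | intermediate
20 | methyl 3-[(1R,2R,5S,8R)-2-methyl-7-oxo-1-[2-(2-oxo-2,5-dihydrofuran-3-yl)ethyl]-5-(prop-1-en-2-yl)-6-oxabicyclo[3.2.1]octan-8-yl]propanoate (CNP0209666.1) | C=C(C)[C@@]12CC[C@@H](C)[C@@](CCC3=CCOC3=O)(C(=O)O1)[C@H]2CCC(=O)OC | target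

**Summary**

Total step count: 11. Longest linear sequence: 10 steps (steps 1 and 3 to 11, from di-tert-butyl malonate); step 2 is a one-step side branch.

**Steps most likely to fail**

Step 5. The cascade may be diverted by competing closure modes (5-exo at C5 or attack on the diene terminus), by the less favoured chair, or by acetate capture or proton loss from the allyl cation before the ester reaches it. The fallback is an iodine atom-transfer sequence of known type that sets out from 8. Deprotonation and iodination of the malonate (NaH, N-iodosuccinimide, THF, 0 °C) should give di-tert-butyl 2-iodo-2-[(2R,5Z)-9-methoxy-9-oxo-5-(prop-1-en-2-yl)non-5-en-2-yl]malonate F1. Irradiation with catalytic (Bu3Sn)2 in benzene at 80 °C should close ring B by the same attack at C10 and transfer iodine to the allyl radical, giving di-tert-butyl (2S,6R)-3-(1-iodopropan-2-ylidene)-2-(3-methoxy-3-oxopropyl)-6-methylcyclohexane-1,1-dicarboxylate F2. On continued heating F2 should ionise and be captured by the axial tert-butyl ester with loss of tert-butyl iodide, returning to the route at 9.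

Step 3. The monocoupling may lose selectivity through a second coupling at the remaining C–Cl bond, or stall through slow transmetalation of the borane while the base deprotonates the malonate. The fallback forms the same bond without base by a Negishi reaction and sets out from 3. Hydroboration–oxidation (9-BBN; NaBO3·4H2O) should give di-tert-butyl (R)-2-(4-hydroxybutan-2-yl)malonate F3. Iodination (PPh3, I2, imidazole) should give di-tert-butyl (R)-2-(4-iodobutan-2-yl)malonate F4, and zinc insertion (Zn, LiCl, THF) the corresponding alkylzinc iodide F5. Trans-selective monoalkylation of 5 with F5 under PdCl2(DPEphos) catalysis in THF returns to the route at 7.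

Step 11. Zinc insertion may be incomplete, the alkylzinc reagent may be lost by protonation or β-hydride elimination after transmetalation, and the bromobutenolide may decompose before it couples. The fallback builds the butenolide by enolate alkylation and sets out from 17. Alkylation with the lithium enolate of 3-(phenylsulfanyl)oxolan-2-one (LiHMDS, THF/DMPU, −78 to 0 °C) should give the α-phenylsulfanyl lactone F6 as a mixture of epimers at the new sulfur-bearing carbon. Oxidation at sulfur (mCPBA, 1 equiv, CH2Cl2, −78 °C) should give the sulfoxide F7, and thermal syn-elimination towards the ring (toluene, 110 °C, CaCO3) returns to the route at 20.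

**Further compounds**

F1 | step 5 | di-tert-butyl 2-iodo-2-[(2R,5Z)-9-methoxy-9-oxo-5-(prop-1-en-2-yl)non-5-en-2-yl]malonate | C=C(C)/C(CC[C@@H](C)C(I)(C(=O)OC(C)(C)C)C(=O)OC(C)(C)C)=C\CCC(=O)OC
F2 | step 5 | di-tert-butyl (2S,6R)-3-(1-iodopropan-2-ylidene)-2-(3-methoxy-3-oxopropyl)-6-methylcyclohexane-1,1-dicarboxylate (alkene geometry not defined) | COC(=O)CC[C@H]1C(=C(C)CI)CC[C@@H](C)C1(C(=O)OC(C)(C)C)C(=O)OC(C)(C)C
F3 | step 3 | di-tert-butyl (R)-2-(4-hydroxybutan-2-yl)malonate | OCC[C@@H](C)C(C(=O)OC(C)(C)C)C(=O)OC(C)(C)C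
F4 | step 3 | di-tert-butyl (R)-2-(4-iodobutan-2-yl)malonate | ICC[C@@H](C)C(C(=O)OC(C)(C)C)C(=O)OC(C)(C)C
F5 | step 3 | alkylzinc iodide from F4 | I[Zn]CC[C@@H](C)C(C(=O)OC(C)(C)C)C(=O)OC(C)(C)C
F6 | step 11 | methyl 3-[(1R,2R,5S,8R)-2-methyl-7-oxo-1-{2-[2-oxo-3-(phenylsulfanyl)oxolan-3-yl]ethyl}-5-(prop-1-en-2-yl)-6-oxabicyclo[3.2.1]octan-8-yl]propanoate (epimers at the sulfur-bearing carbon) | C=C(C)[C@@]12CC[C@@H](C)[C@@](CCC3(Sc4ccccc4)CCOC3=O)(C(=O)O1)[C@H]2CCC(=O)OC
F7 | step 11 | sulfoxide of F6 (phenylsulfinyl in place of phenylsulfanyl) | C=C(C)[C@@]12CC[C@@H](C)[C@@](CCC3(S(=O)c4ccccc4)CCOC3=O)(C(=O)O1)[C@H]2CCC(=O)OC
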